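**Plan**
1. Retrosynthesis (labdane numbering): the 2α-OH goes back to a C2 ketone. Ring A then shows a Diels–Alder retron: oxygen on C2 (read as enol ether C1=C2), the C19 carboxyl on C4, and the fusion bond C5–C10 shared by rings A and B. C5–C10 and C3–C4 are cut together to an acyclic triene, which is cut further at C4=C5 (Z-olefination), C6–C7 and C8–C9 (two Claisen rearrangements) and C1–C2 (alkynylation), down to methyl geranate.
2. Forward: methyl geranate supplies C9, C11–C16, C10, C20 and C1. An alkyne adds C2/C3, the first vinyl ether C8 and C17, an iminium salt C7, the second vinyl ether C6/C5, a phosphonate C4/C18/C19. The chain ends as a 2-silyloxy diene (C3=C2–C1=C10) and a Z-2-methylenoate (C4=C5) joined by C6–C9.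
3. Rings A and B arise together in one intramolecular Diels–Alder step; no other cyclisation is needed.
4. Stereochemistry: C9 from a catalytic asymmetric alkynylation followed by 1,3-chirality transfer in the first Claisen rearrangement. C4, C5 and C10 come from the cycloaddition (Z dienophile, silyl ester exo, C9 side chain equatorial on the chair tether). C2 comes from hydride delivery by the axial C19 carboxyl group.
5. Helpers: the silyl-capped alkyne (masked acetyl group) and three silyl groups (dienol ether, two silyl esters), all removed within the route.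

Key step: step 11

Remark: the (S,S)-antipode of ProPhenol is assumed to deliver the alkyne to the Si face of enal 3 (8R carbinol); the other antipode is used if a Mosher ester analysis shows the opposite sense.

**Step 1**
Reactants: 1 methyl geranate [methyl (2E)-3,7-dimethylocta-2,6-dienoate]
Product: 3 methyl (2E,6E)-3,7-dimethyl-8-oxoocta-2,6-dienoate, via allylic alcohol 2 (not isolated)
Conditions: SeO2 (0.3 equiv), t-BuOOH (3 equiv), salicylic acid (0.1 equiv), CH2Cl2, 0 °C to rt; filter; MnO2, CH2Cl2, rt
Reagents that add atoms: selenium dioxide O=[Se]=O; tert-butyl hydroperoxide CC(C)(C)OO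
Why: Catalytic SeO2 allylic oxidation (ene reaction, then [2,3]-sigmatropic shift) should attack the electron-rich 6,7-olefin at its E-methyl group, the ester-conjugated 2,3-olefin being deactivated, and MnO2 then takes the allylic alcohol on to the E-enal.

**Step 2**
Reactants: 3 methyl (2E,6E)-3,7-dimethyl-8-oxoocta-2,6-dienoate; 4 ethynyl(trimethyl)silane
Product: 5 methyl (2E,6E,8R)-8-hydroxy-3,7-dimethyl-10-(trimethylsilyl)deca-2,6-dien-9-ynoate
Conditions: (S,S)-ProPhenol (20 mol %), Me2Zn (3 equiv), 4 (3 equiv), Ph3PO (40 mol %), toluene, 4 °C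
Reagents that add atoms: none
Why: Zinc–ProPhenol-catalysed enantioselective alkynylation of an aldehyde, in which the dinuclear zinc complex delivers the zinc acetylide to one face of the α-methyl enal and should set the 8R carbinol, while the ester is inert to Me2Zn.

**Step 3**
Reactants: 5 methyl (2E,6E,8R)-8-hydroxy-3,7-dimethyl-10-(trimethylsilyl)deca-2,6-dien-9-ynoate
Product: 7 methyl (2E,6S,7E)-3,7-dimethyl-6-(2-oxoethyl)-10-(trimethylsilyl)deca-2,7-dien-9-ynoate, via allyl vinyl ether 6 (not isolated)
Conditions: ethyl vinyl ether (solvent), Hg(OAc)2 (0.3 equiv), reflux; Et3N, evaporate; toluene, 100 °C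
Reagents that add atoms: ethyl vinyl ether C=COCC
Why: Transvinylation then Claisen rearrangement through a chair transition state with the alkynyl group pseudo-equatorial should transfer the carbinol chirality suprafacially to C9 (6S here) and place the alkyne trans to C9 on the new trisubstituted olefin, the competing propargylic shift being slowed by the silyl cap.

**Step 4**
Reactants: 7 methyl (2E,6S,7E)-3,7-dimethyl-6-(2-oxoethyl)-10-(trimethylsilyl)deca-2,7-dien-9-ynoate
Product: 9 methyl (2E,6R,7E)-3,7-dimethyl-6-(3-oxoprop-1-en-2-yl)-10-(trimethylsilyl)deca-2,7-dien-9-ynoate, via Mannich base 8 (not isolated)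
Conditions: CH2=NMe2+ I− (3 equiv), Et3N (5 equiv), CH2Cl2, rt
Reagents that add atoms: N,N-dimethylmethyleneiminium iodide C=[N+](C)C.[I-]
Why: Mannich reaction of the aldehyde with the iminium salt and β-elimination of dimethylamine (α-methylenation of an aldehyde) is a mild amine-base process that should leave the allylic C9 stereocentre untouched (the descriptor changes only by priority).

**Step 5**
Reactants: 9 methyl (2E,6R,7E)-3,7-dimethyl-6-(3-oxoprop-1-en-2-yl)-10-(trimethylsilyl)deca-2,7-dien-9-ynoate
Product: 10 methyl (2E,6R,7E)-6-(3-hydroxyprop-1-en-2-yl)-3,7-dimethyl-10-(trimethylsilyl)deca-2,7-dien-9-ynoate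
Conditions: NaBH4, CeCl3·7H2O, MeOH, −40 °C
Reagents that add atoms: none
Why: Luche reduction gives 1,2-delivery of hydride to the enal and should leave the conjugated ester and the enyne alone.

**Step 6**
Reactants: 10 methyl (2E,6R,7E)-6-(3-hydroxyprop-1-en-2-yl)-3,7-dimethyl-10-(trimethylsilyl)deca-2,7-dien-9-ynoate
Product: 12 methyl (2E,6S,7E)-3,7-dimethyl-6-(5-oxopent-1-en-2-yl)-10-(trimethylsilyl)deca-2,7-dien-9-ynoate, via allyl vinyl ether 11 (not isolated)
Conditions: ethyl vinyl ether (solvent), Hg(OAc)2 (0.3 equiv), reflux; Et3N, evaporate; toluene, 130 °C (sealed tube)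
Reagents that add atoms: ethyl vinyl ether C=COCC
Why: A second transvinylation and Claisen rearrangement moves the 1,1-disubstituted olefin one carbon along, so that the former CH2OH carbon becomes the C17 methylene and C6/C5 are added as a 4-pentenal, with no new stereocentre.

**Step 7**
Reactants: 12 methyl (2E,6S,7E)-3,7-dimethyl-6-(5-oxopent-1-en-2-yl)-10-(trimethylsilyl)deca-2,7-dien-9-ynoate; 13 ethyl 2-[bis(2,2,2-trifluoroethoxy)phosphoryl]propanoate
Product: 14 1-ethyl 12-methyl (2Z,7S,10E)-2,10-dimethyl-6-methylidene-7-[(2E)-5-(trimethylsilyl)pent-2-en-4-yn-2-yl]dodeca-2,10-dienedioate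
Conditions: 13, KN(SiMe3)2, 18-crown-6, THF, −78 °C; then 12
Reagents that add atoms: none
Why: Still–Gennari olefination with the electron-poor phosphonate under dissociating conditions should give the Z-2-methyl-2-enoate by kinetically controlled elimination, which places the ester cis to the chain as the C19 (4β) carboxyl requires.

**Step 8**
Reactants: 14 1-ethyl 12-methyl (2Z,7S,10E)-2,10-dimethyl-6-methylidene-7-[(2E)-5-(trimethylsilyl)pent-2-en-4-yn-2-yl]dodeca-2,10-dienedioate
Product: 15 (2Z,7S,10E)-2,10-dimethyl-6-methylidene-7-[(2E)-pent-2-en-4-yn-2-yl]dodeca-2,10-dienedioic acid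
Conditions: LiOH·H2O (8 equiv), THF/MeOH/H2O, rt to 40 °C; 1 M HCl to pH 3
Reagents that add atoms: lithium hydroxide [Li+].[OH-]; water O
Why: Saponification of both unhindered conjugated esters and hydroxide-induced protodesilylation of the alkynylsilane in one operation, placed before the enone exists because C9–H is then still a non-acidic bis-allylic position.

**Step 9**
Reactants: 15 (2Z,7S,10E)-2,10-dimethyl-6-methylidene-7-[(2E)-pent-2-en-4-yn-2-yl]dodeca-2,10-dienedioic acid
Product: 16 (2Z,7S,10E)-2,10-dimethyl-6-methylidene-7-[(2E)-4-oxopent-2-en-2-yl]dodeca-2,10-dienedioic acid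
Conditions: (IPr)AuCl (2 mol %) [IPr = 1,3-bis(2,6-diisopropylphenyl)imidazol-2-ylidene], AgSbF6 (2 mol %), 1,4-dioxane/H2O, 60 °C
Reagents that add atoms: water O
Why: Gold-catalysed Markovnikov hydration of the terminal alkyne of the conjugated enyne should give the methyl ketone (the E-enone) under near-neutral conditions, the trans relation of the alkyne to C9 ruling out enyne cycloisomerisation with the C8 methylene.

**Step 10**
Reactants: 16 (2Z,7S,10E)-2,10-dimethyl-6-methylidene-7-[(2E)-4-oxopent-2-en-2-yl]dodeca-2,10-dienedioic acid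
Product: 17 bis[tert-butyl(dimethyl)silyl] (2Z,7S,10E)-7-[(2E)-4-{[tert-butyl(dimethyl)silyl]oxy}penta-2,4-dien-2-yl]-2,10-dimethyl-6-methylidenedodeca-2,10-dienedioate
Conditions: TBSOTf (3.5 equiv), Et3N (5 equiv), CH2Cl2, −78 to 0 °C; pentane, filter under argon, concentrate (used crude)
Reagents that add atoms: tert-butyldimethylsilyl trifluoromethanesulfonate CC(C)(C)[Si](C)(C)OS(=O)(=O)C(F)(F)F
Why: Soft enolisation, in which the silyl triflate activates the enone and triethylamine removes the most accessible proton (C3 methyl) at low temperature, should give the cross-conjugated 2-silyloxy-1,3-diene while both acids are capped as silyl esters in the same flask.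

**Step 11**
Reactants: 17 bis[tert-butyl(dimethyl)silyl] (2Z,7S,10E)-7-[(2E)-4-{[tert-butyl(dimethyl)silyl]oxy}penta-2,4-dien-2-yl]-2,10-dimethyl-6-methylidenedodeca-2,10-dienedioate
Product: 19 (4S,5R,9S,10R,13E)-2-oxolabda-8(17),13-diene-15,19-dioic acid, via silyl enol ether cycloadduct 18 (not isolated)
Conditions: toluene (0.005 M), BHT, 180 °C (sealed, base-washed glass); then 1 M HCl, THF, rt
Reagents that add atoms: none
Why: Thermal, concerted but asynchronous [4+2] cycloaddition (intramolecular Diels–Alder reaction of a 1,7,9-decatriene) between the 2-silyloxy diene C3=C2–C1=C10 and the Z-2-methylenoate C4=C5 forms C5–C10 and C3–C4; the closest known reaction type is the thermal cyclisation of 2-silyloxy-decatrienoates to decalones. Ring A (C10, C1, C2, C3, C4, C5) is closed by the cycloaddition itself and ring B (C5 to C10) by the C5–C10 bond in the fused mode, the four-carbon tether C6–C9 adopting a chair. C4 is set by the Z geometry of the dienophile (carboxyl cis to C6) and suprafacial addition, the trans relation of H-5 to the C10 methyl by the anti transition state with the tether and the bulky silyl ester exo and the C18 methyl endo, and the diene face by C9, whose side chain sits pseudo-equatorial on the chair tether, away from the forming bond. The step needs fused regiochemistry against the electronic preference of the 2-silyloxy diene, which the short tether enforces, and chemoselectivity over the side-chain enoate, which could add only by joining two fully substituted carbons in a five-membered ring. The 1,5-hydrogen shift between the C20 methyl and C3 is reversible and returns the same diene geometry. Acidic work-up then cleaves the silyl enol ether and both silyl esters to the 2-keto diacid.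

**Step 12**
Reactants: 19 (4S,5R,9S,10R,13E)-2-oxolabda-8(17),13-diene-15,19-dioic acid
Product: 20 hypoxyterpoid A [(2R,4S,5R,9S,10R,13E)-2-hydroxylabda-8(17),13-diene-15,19-dioic acid, 2α-OH]
Conditions: Me4NBH(OAc)3 (4 equiv), MeCN/AcOH (10:1), −20 °C to rt
Reagents that add atoms: none
Why: Proposed new method: the axial C19 carboxylic acid should exchange for acetate on boron to give an acyloxy(diacetoxy)borohydride held on the β face, 1,3-diaxial to C2, which delivers hydride through a seven-membered transition state to the β face of the ketone and so gives the equatorial 2α-alcohol, whereas triacetoxyborohydride itself does not reduce ketones at a useful rate and external hydrides would attack the α face away from C19 and C20; the closest known reaction type is the Evans–Saksena hydroxyl-directed reduction of β-hydroxy ketones with the same reagent, here with a carboxyl group as the delivering ligand.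

**Compound list**
1 | methyl geranate, methyl (2E)-3,7-dimethylocta-2,6-dienoate | COC(=O)/C=C(C)/CCC=C(C)C | starting material
2 | methyl (2E,6E)-8-hydroxy-3,7-dimethylocta-2,6-dienoate | COC(=O)/C=C(C)/CC/C=C(C)/CO | intermediate
3 | methyl (2E,6E)-3,7-dimethyl-8-oxoocta-2,6-dienoate | COC(=O)/C=C(C)/CC/C=C(C)/C=O | intermediate
4 | ethynyl(trimethyl)silane | C#C[Si](C)(C)C | starting material
5 | methyl (2E,6E,8R)-8-hydroxy-3,7-dimethyl-10-(trimethylsilyl)deca-2,6-dien-9-ynoate | COC(=O)/C=C(C)/CC/C=C(C)/[C@@H](O)C#C[Si](C)(C)C | intermediate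
6 | methyl (2E,6E,8R)-8-(ethenyloxy)-3,7-dimethyl-10-(trimethylsilyl)deca-2,6-dien-9-ynoate | COC(=O)/C=C(C)/CC/C=C(C)/[C@@H](OC=C)C#C[Si](C)(C)C | intermediate
7 | methyl (2E,6S,7E)-3,7-dimethyl-6-(2-oxoethyl)-10-(trimethylsilyl)deca-2,7-dien-9-ynoate | COC(=O)/C=C(C)/CC[C@@H](CC=O)/C(C)=C/C#C[Si](C)(C)C | intermediate
8 | methyl (2E,6S,7E)-6-[1-(dimethylamino)-3-oxopropan-2-yl]-3,7-dimethyl-10-(trimethylsilyl)deca-2,7-dien-9-ynoate (both epimers at the aminomethyl-bearing carbon) | COC(=O)/C=C(C)/CC[C@@H](C(CN(C)C)C=O)/C(C)=C/C#C[Si](C)(C)C | intermediate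
9 | methyl (2E,6R,7E)-3,7-dimethyl-6-(3-oxoprop-1-en-2-yl)-10-(trimethylsilyl)deca-2,7-dien-9-ynoate | COC(=O)/C=C(C)/CC[C@@H](C(=C)C=O)/C(C)=C/C#C[Si](C)(C)C | intermediate
10 | methyl (2E,6R,7E)-6-(3-hydroxyprop-1-en-2-yl)-3,7-dimethyl-10-(trimethylsilyl)deca-2,7-dien-9-ynoate | COC(=O)/C=C(C)/CC[C@@H](C(=C)CO)/C(C)=C/C#C[Si](C)(C)C | intermediate
11 | methyl (2E,6R,7E)-6-[3-(ethenyloxy)prop-1-en-2-yl]-3,7-dimethyl-10-(trimethylsilyl)deca-2,7-dien-9-ynoate | COC(=O)/C=C(C)/CC[C@@H](C(=C)COC=C)/C(C)=C/C#C[Si](C)(C)C | intermediate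
12 | methyl (2E,6S,7E)-3,7-dimethyl-6-(5-oxopent-1-en-2-yl)-10-(trimethylsilyl)deca-2,7-dien-9-ynoate | COC(=O)/C=C(C)/CC[C@@H](C(=C)CCC=O)/C(C)=C/C#C[Si](C)(C)C | intermediate
13 | ethyl 2-[bis(2,2,2-trifluoroethoxy)phosphoryl]propanoate | CCOC(=O)C(C)P(=O)(OCC(F)(F)F)OCC(F)(F)F | starting material
14 | 1-ethyl 12-methyl (2Z,7S,10E)-2,10-dimethyl-6-methylidene-7-[(2E)-5-(trimethylsilyl)pent-2-en-4-yn-2-yl]dodeca-2,10-dienedioate | COC(=O)/C=C(C)/CC[C@@H](C(=C)CC/C=C(C)\C(=O)OCC)/C(C)=C/C#C[Si](C)(C)C | intermediate
15 | (2Z,7S,10E)-2,10-dimethyl-6-methylidene-7-[(2E)-pent-2-en-4-yn-2-yl]dodeca-2,10-dienedioic acid | OC(=O)/C=C(C)/CC[C@@H](C(=C)CC/C=C(C)\C(=O)O)/C(C)=C/C#C | intermediate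
16 | (2Z,7S,10E)-2,10-dimethyl-6-methylidene-7-[(2E)-4-oxopent-2-en-2-yl]dodeca-2,10-dienedioic acid | OC(=O)/C=C(C)/CC[C@@H](C(=C)CC/C=C(C)\C(=O)O)/C(C)=C/C(C)=O | intermediate
17 | bis[tert-butyl(dimethyl)silyl] (2Z,7S,10E)-7-[(2E)-4-{[tert-butyl(dimethyl)silyl]oxy}penta-2,4-dien-2-yl]-2,10-dimethyl-6-methylidenedodeca-2,10-dienedioate | CC(C)(C)[Si](C)(C)OC(=O)/C=C(C)/CC[C@@H](C(=C)CC/C=C(C)\C(=O)O[Si](C)(C)C(C)(C)C)/C(C)=C/C(=C)O[Si](C)(C)C(C)(C)C | intermediate
18 | bis[tert-butyl(dimethyl)silyl] (4S,5R,9S,10R,13E)-2-{[tert-butyl(dimethyl)silyl]oxy}labda-1,8(17),13-triene-15,19-dioate | C=C1CC[C@@H]2[C@](C)(C=C(O[Si](C)(C)C(C)(C)C)C[C@]2(C)C(=O)O[Si](C)(C)C(C)(C)C)[C@H]1CC/C(C)=C/C(=O)O[Si](C)(C)C(C)(C)C | intermediate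
19 | (4S,5R,9S,10R,13E)-2-oxolabda-8(17),13-diene-15,19-dioic acid | C=C1CC[C@@H]2[C@](C)(CC(=O)C[C@]2(C)C(=O)O)[C@H]1CC/C(C)=C/C(=O)O | intermediate
20 | hypoxyterpoid A, (2R,4S,5R,9S,10R,13E)-2-hydroxylabda-8(17),13-diene-15,19-dioic acid | C=C1CC[C@@H]2[C@](C)(C[C@@H](O)C[C@]2(C)C(=O)O)[C@H]1CC/C(C)=C/C(=O)O | target

**Count and risks**
Total steps: 12. Longest linear sequence: 12 steps (from 1).

Steps most likely to fail:

1. Step 12. Hydride may be transferred by reagent that is not bound to the C19 carboxyl, or ligand exchange may be too slow; either leads to attack on the open α face and the axial alcohol. Fallback (known chemistry, thermodynamic instead of directed control): setting out from 19, NaBH4 in aqueous NaOH/MeOH reduces from the α face to the 2β-epimer of hypoxyterpoid A F1, kept as the dicarboxylate so that it cannot lactonise. Alkoxide hydride-transfer equilibration (KOtBu, catalytic fluorenone, t-BuOH/toluene, reflux; Oppenauer/Meerwein–Ponndorf–Verley type) should then drain F1 into the equatorial alcohol, which relieves two syn-axial interactions, and the route is rejoined at 20.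

2. Step 11. The cycloaddition may be too slow at a temperature the silyl dienol ether tolerates, or exo/endo discrimination may be poor and give the cis-fused, C4-epimeric skeleton. Fallback (dienophile redesigned as an isolable, more electron-poor ester so that the cyclisation can run at lower temperature with a purified diene): setting out from 16, both carboxylates are alkylated with 2,2,2-trifluoroethyl triflate (Cs2CO3, DMF) to the bis(trifluoroethyl) ester F2. TBSOTf/Et3N gives the silyl dienol ether F3, which is cyclised in toluene to the cycloadduct F4. LiOH in aqueous THF followed by 1 M HCl cleaves the activated esters and the enol ether, and the route is rejoined at 19.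

3. Step 3. The slim alkynyl group may not hold the pseudo-equatorial position in the chair, which would lower the olefin geometry control and the chirality transfer, and the propargylic shift may compete. Fallback (a rearrangement with a substituted ketene aminal that enforces the equatorial placing, followed by reduction): setting out from 5, Eschenmoser–Claisen rearrangement (N,N-dimethylacetamide dimethyl acetal, xylene, 140 °C) gives the dimethylamide F5. Chemoselective amide-to-aldehyde reduction (Tf2O, 2-fluoropyridine, then Et3SiH; aqueous citric acid) spares the ester, and the route is rejoined at 7.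

**Further compounds**
F1 | step 12 | (2S,4S,5R,9S,10R,13E)-2-hydroxylabda-8(17),13-diene-15,19-dioic acid (2β-epimer of the target) | C=C1CC[C@@H]2[C@](C)(C[C@H](O)C[C@]2(C)C(=O)O)[C@H]1CC/C(C)=C/C(=O)O
F2 | step 11 | bis(2,2,2-trifluoroethyl) (2Z,7S,10E)-2,10-dimethyl-6-methylidene-7-[(2E)-4-oxopent-2-en-2-yl]dodeca-2,10-dienedioate | FC(F)(F)COC(=O)/C=C(C)/CC[C@@H](C(=C)CC/C=C(C)\C(=O)OCC(F)(F)F)/C(C)=C/C(C)=O
F3 | step 11 | bis(2,2,2-trifluoroethyl) (2Z,7S,10E)-7-[(2E)-4-{[tert-butyl(dimethyl)silyl]oxy}penta-2,4-dien-2-yl]-2,10-dimethyl-6-methylidenedodeca-2,10-dienedioate | FC(F)(F)COC(=O)/C=C(C)/CC[C@@H](C(=C)CC/C=C(C)\C(=O)OCC(F)(F)F)/C(C)=C/C(=C)O[Si](C)(C)C(C)(C)C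
F4 | step 11 | bis(2,2,2-trifluoroethyl) (4S,5R,9S,10R,13E)-2-{[tert-butyl(dimethyl)silyl]oxy}labda-1,8(17),13-triene-15,19-dioate | C=C1CC[C@@H]2[C@](C)(C=C(O[Si](C)(C)C(C)(C)C)C[C@]2(C)C(=O)OCC(F)(F)F)[C@H]1CC/C(C)=C/C(=O)OCC(F)(F)F
F5 | step 3 | methyl (2E,6S,7E)-6-[2-(dimethylamino)-2-oxoethyl]-3,7-dimethyl-10-(trimethylsilyl)deca-2,7-dien-9-ynoate | COC(=O)/C=C(C)/CC[C@@H](CC(=O)N(C)C)/C(C)=C/C#C[Si](C)(C)C
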